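Retrosynthesis: after removal of two O-allyl groups, the C4–C4a bond of ring C is cut together with a 1,2-shift of ring B (from C3 back to C4), which unfolds the isoflavan into the acyclic (R)-mesylate ArA–O–CH2–CH(OMs)–CH2–ArB; this is cut at O1–C2 (phenol + epoxide), at C4–C1' (aryl Grignard + epichlorohydrin) and at the prenyl–ring B bond.
Forward: the ring B bromide is prenylated and allylated, joined through C1' to (R)-epichlorohydrin, the chlorohydrin is etherified by the ring A phenol, and ring C is closed last at C4–C4a while ring B moves from C4 to C3; rings A and B are bought as arenes.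
Enabling feature: ring B carries oxygen at C2' and C4', ortho and para to C1', so C1' can bridge C3 and C4 as a spirocyclopropane arenium (phenonium) ion; its ring strain and lost aromaticity drive attack at C4 by C4a of ring A, which is ortho to O1 and 5-OMe and para to O7.
Ring A comes from symmetric 2,6-dihydroxy-4-methoxybenzaldehyde, so the formyl group is in place from the start and C4a is the only open position ortho to O1.
Stereochemistry: the single stereocentre C3 derives from (R)-epichlorohydrin; aryl bridging inverts the mesylate carbon stereospecifically and should deliver 3R.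

Key step: step 7

Assumption: 2,6-dihydroxy-4-methoxybenzaldehyde is taken as a purchasable compound, like the other three starting materials.

Step 1
Reactants: 1 2-bromo-5-methoxyphenol; 2 1-bromo-3-methylbut-2-ene (prenyl bromide)
Product: 3 6-bromo-3-methoxy-2-(3-methylbut-2-en-1-yl)phenol
Conditions: NaH (1.05 equiv), toluene, 0 °C to rt
Reagents that add atoms: none
Why: In the non-polar solvent the sodium phenoxide reacts as a tight ion pair that steers the allylic bromide to the carbon ortho to oxygen (ortho-selective C-prenylation of a phenoxide), and the only free ortho position is C6 because C2 carries bromine.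

Step 2
Reactants: 3 6-bromo-3-methoxy-2-(3-methylbut-2-en-1-yl)phenol
Product: 4 1-bromo-4-methoxy-3-(3-methylbut-2-en-1-yl)-2-(prop-2-en-1-yloxy)benzene
Conditions: allyl bromide, K2CO3, DMF, 50 °C
Reagents that add atoms: allyl bromide, C=CCBr
Why: Williamson ether synthesis on the hindered phenol masks the C2' oxygen as an allyl ether that is inert to the Grignard chemistry that follows.

Step 3
Reactants: 4 1-bromo-4-methoxy-3-(3-methylbut-2-en-1-yl)-2-(prop-2-en-1-yloxy)benzene; 5 (R)-epichlorohydrin
Product: 7 (2R)-1-chloro-3-[4-methoxy-3-(3-methylbut-2-en-1-yl)-2-(prop-2-en-1-yloxy)phenyl]propan-2-ol, via arylmagnesium bromide 6 (not isolated)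
Conditions: Mg turnings, THF, 40 °C; then CuI (10 mol%), 5, −30 to 0 °C; H2O quench
Reagents that add atoms: none
Why: Grignard formation followed by CuI-catalysed epoxide ring opening at the unsubstituted ring carbon of epichlorohydrin leaves the carbinol stereocentre untouched, so it stays R.

Step 4
Reactants: 8 2,6-dihydroxy-4-methoxybenzaldehyde
Product: 9 2-hydroxy-4-methoxy-6-(prop-2-en-1-yloxy)benzaldehyde
Conditions: allyl bromide (1.0 equiv), K2CO3 (1.05 equiv), DMF, rt
Reagents that add atoms: allyl bromide, C=CCBr
Why: Williamson mono-etherification of a symmetric bis-phenol should stop after one alkylation because the remaining hydroxyl is tied up in the hydrogen bond to the formyl group and reacts much more slowly.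

Step 5
Reactants: 7 (2R)-1-chloro-3-[4-methoxy-3-(3-methylbut-2-en-1-yl)-2-(prop-2-en-1-yloxy)phenyl]propan-2-ol; 9 2-hydroxy-4-methoxy-6-(prop-2-en-1-yloxy)benzaldehyde
Product: 11 2-({(2R)-2-hydroxy-3-[4-methoxy-3-(3-methylbut-2-en-1-yl)-2-(prop-2-en-1-yloxy)phenyl]propyl}oxy)-4-methoxy-6-(prop-2-en-1-yloxy)benzaldehyde, via epoxide 10 (not isolated)
Conditions: K2CO3 (2.5 equiv), DMF, 80 °C
Reagents that add atoms: none
Why: Base closes the chlorohydrin to the terminal epoxide (intramolecular Williamson reaction) and the phenoxide of 9 opens it by SN2 attack at the CH2 carbon, so the C–O bond of the stereocentre is never broken and it stays R.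

Step 6
Reactants: 11 2-({(2R)-2-hydroxy-3-[4-methoxy-3-(3-methylbut-2-en-1-yl)-2-(prop-2-en-1-yloxy)phenyl]propyl}oxy)-4-methoxy-6-(prop-2-en-1-yloxy)benzaldehyde
Product: 12 (2R)-1-[2-formyl-5-methoxy-3-(prop-2-en-1-yloxy)phenoxy]-3-[4-methoxy-3-(3-methylbut-2-en-1-yl)-2-(prop-2-en-1-yloxy)phenyl]propan-2-yl methanesulfonate
Conditions: MsCl, Et3N, CH2Cl2, −20 to 0 °C; used without storage
Reagents that add atoms: methanesulfonyl chloride, CS(=O)(=O)Cl
Why: O-sulfonylation (mesylation) of the only free hydroxyl takes place at oxygen with retention at carbon, both phenols being masked as allyl ethers.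

Step 7
Reactants: 12 (2R)-1-[2-formyl-5-methoxy-3-(prop-2-en-1-yloxy)phenoxy]-3-[4-methoxy-3-(3-methylbut-2-en-1-yl)-2-(prop-2-en-1-yloxy)phenyl]propan-2-yl methanesulfonate
Product: 14 (3R)-5-methoxy-3-[4-methoxy-3-(3-methylbut-2-en-1-yl)-2-(prop-2-en-1-yloxy)phenyl]-7-(prop-2-en-1-yloxy)-3,4-dihydro-2H-chromene-8-carbaldehyde, via phenonium mesylate ion pair 13 (not isolated)
Conditions: 2,6-di-tert-butyl-4-methylpyridine (1.5 equiv), (CF3)2CHOH (0.01 M), 25 to 50 °C
Reagents that add atoms: none
Why: Proposed new method: in the strongly ionising and weakly nucleophilic solvent the mesylate should leave with anti assistance from C1' of ring B, whose C2' and C4' oxygens stabilise the bridged spiro[2.5]octadienyl (phenonium) ion 13, and C4a of ring A should then open the strained three-membered ring at its CH2 carbon (C4) with re-aromatisation of ring B, the hindered pyridine taking the proton, so that the C4–C4a bond forms while ring B ends on C3. The closest known reaction types are the aryl-assisted solvolysis of 1-aryl-2-propyl sulfonates, the Friedel–Crafts arylation of aryl-bridged ions by electron-rich arenes in (CF3)2CHOH and the 6-endo epoxy-arene cyclisation of aryl glycidyl ethers to chroman-3-ols. Ring C closes in the 6-endo-tet mode with respect to the three-membered ring (its C3–C4 bond becomes part of the new ring); the competing 5-exo opening at C3 is disfavoured because C3 is the substituted carbon, is deactivated by the aryloxymethyl group and would need a backside attack inside a five-membered ring that holds two aromatic carbons. The new stereocentre C3 is controlled by the substrate: bridging inverts the mesylate carbon and the attack at C4 leaves C3 untouched, so the R mesylate should give the 3R chroman. The step needs attack through C4a only, secured because the other position ortho to O1 carries the formyl group, and it needs the prenyl and allyl alkenes to stay unprotonated, secured by the base that takes up the methanesulfonic acid.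

Step 8
Reactants: 14 (3R)-5-methoxy-3-[4-methoxy-3-(3-methylbut-2-en-1-yl)-2-(prop-2-en-1-yloxy)phenyl]-7-(prop-2-en-1-yloxy)-3,4-dihydro-2H-chromene-8-carbaldehyde
Product: 15 (3R)-7-hydroxy-3-[2-hydroxy-4-methoxy-3-(3-methylbut-2-en-1-yl)phenyl]-5-methoxy-3,4-dihydro-2H-chromene-8-carbaldehyde
Conditions: Pd(PPh3)4 (5 mol%), K2CO3, MeOH, rt; neutral work-up
Reagents that add atoms: none
Why: Zerovalent palladium ionises both aryl allyl ethers to π-allyl complexes that methoxide captures (Tsuji–Trost type deallylation), while the C-bound prenyl group, the aldehyde and the stereocentre are not affected.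

Compound list
1 | 2-bromo-5-methoxyphenol | COc1ccc(Br)c(O)c1 | starting material
2 | 1-bromo-3-methylbut-2-ene (prenyl bromide) | CC(C)=CCBr | starting material
3 | 6-bromo-3-methoxy-2-(3-methylbut-2-en-1-yl)phenol | COc1ccc(Br)c(O)c1CC=C(C)C | intermediate
4 | 1-bromo-4-methoxy-3-(3-methylbut-2-en-1-yl)-2-(prop-2-en-1-yloxy)benzene | COc1ccc(Br)c(OCC=C)c1CC=C(C)C | intermediate
5 | (R)-epichlorohydrin, (2R)-2-(chloromethyl)oxirane | ClC[C@H]1CO1 | starting material
6 | [4-methoxy-3-(3-methylbut-2-en-1-yl)-2-(prop-2-en-1-yloxy)phenyl]magnesium bromide (formed in the flask) | COc1ccc([Mg]Br)c(OCC=C)c1CC=C(C)C | intermediate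
7 | (2R)-1-chloro-3-[4-methoxy-3-(3-methylbut-2-en-1-yl)-2-(prop-2-en-1-yloxy)phenyl]propan-2-ol | O[C@@H](CCl)Cc1ccc(OC)c(CC=C(C)C)c1OCC=C | intermediate
8 | 2,6-dihydroxy-4-methoxybenzaldehyde | COc1cc(O)c(C=O)c(O)c1 | starting material
9 | 2-hydroxy-4-methoxy-6-(prop-2-en-1-yloxy)benzaldehyde | COc1cc(O)c(C=O)c(OCC=C)c1 | intermediate
10 | (2R)-2-{[4-methoxy-3-(3-methylbut-2-en-1-yl)-2-(prop-2-en-1-yloxy)phenyl]methyl}oxirane (formed in the flask) | C1O[C@@H]1Cc2ccc(OC)c(CC=C(C)C)c2OCC=C | intermediate
11 | 2-({(2R)-2-hydroxy-3-[4-methoxy-3-(3-methylbut-2-en-1-yl)-2-(prop-2-en-1-yloxy)phenyl]propyl}oxy)-4-methoxy-6-(prop-2-en-1-yloxy)benzaldehyde | O[C@@H](COc1cc(OC)cc(OCC=C)c1C=O)Cc1ccc(OC)c(CC=C(C)C)c1OCC=C | intermediate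
12 | (2R)-1-[2-formyl-5-methoxy-3-(prop-2-en-1-yloxy)phenoxy]-3-[4-methoxy-3-(3-methylbut-2-en-1-yl)-2-(prop-2-en-1-yloxy)phenyl]propan-2-yl methanesulfonate | CS(=O)(=O)O[C@@H](COc1cc(OC)cc(OCC=C)c1C=O)Cc1ccc(OC)c(CC=C(C)C)c1OCC=C | intermediate
13 | phenonium methanesulfonate ion pair: ring B bridges C3 and C4 as a spiro[2.5]octadienyl cation, drawn as the C4' oxocarbenium form, spiro carbon configuration open (formed in the flask) | C=CCOC1=C(CC=C(C)C)C(=[O+]C)C=CC12C[C@H]2COc3cc(OC)cc(OCC=C)c3C=O.CS(=O)(=O)[O-] | intermediate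
14 | (3R)-5-methoxy-3-[4-methoxy-3-(3-methylbut-2-en-1-yl)-2-(prop-2-en-1-yloxy)phenyl]-7-(prop-2-en-1-yloxy)-3,4-dihydro-2H-chromene-8-carbaldehyde | COc1ccc([C@@H]2COc3c(C=O)c(OCC=C)cc(OC)c3C2)c(OCC=C)c1CC=C(C)C | intermediate
15 | (3R)-7-hydroxy-3-[2-hydroxy-4-methoxy-3-(3-methylbut-2-en-1-yl)phenyl]-5-methoxy-3,4-dihydro-2H-chromene-8-carbaldehyde | COc1ccc([C@@H]2COc3c(C=O)c(O)cc(OC)c3C2)c(O)c1CC=C(C)C | target

Total step count: 8. Longest linear sequence: 7 steps (steps 1, 2, 3, 5, 6, 7 and 8; step 4 is a one-step side branch).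

Steps most likely to fail

Step 7 (bears the new-method label). What may go wrong: ring A may open the bridged ion at C3 instead of C4, or displace the mesylate directly without aryl shift; either closes a five-membered ring. The C2' oxygen of ring B may take part instead of C1'. The ion may also be captured by solvent or lose a proton if the formyl-bearing ring A attacks too slowly. Fallback with known chemistry, setting out from 7 and 8 and coming back at 15: the carbon–carbon bond and the ring closure are made in separate operations. Chlorohydrin 7 is closed with K2CO3 in MeOH and epoxide 10 is isolated. Epoxide 10 and an excess of the symmetric aldehyde 8 in (CF3)2CHOH with catalytic Sc(OTf)3 should undergo the intermolecular Friedel–Crafts ring-opening arylation that is established for aryl-bridged ions in this solvent. Ring B shifts to the central carbon and the only available position of 8 is alkylated, to give 2,6-dihydroxy-3-{(2R)-3-hydroxy-2-[4-methoxy-3-(3-methylbut-2-en-1-yl)-2-(prop-2-en-1-yloxy)phenyl]propyl}-4-methoxybenzaldehyde F1. Mitsunobu etherification (PPh3, DIAD, THF) of the primary alcohol with the neighbouring phenol should close ring C at O1–C2 to (3R)-7-hydroxy-5-methoxy-3-[4-methoxy-3-(3-methylbut-2-en-1-yl)-2-(prop-2-en-1-yloxy)phenyl]-3,4-dihydro-2H-chromene-8-carbaldehyde F2. Deallylation under the conditions of step 8 then gives 15.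

Step 1. What may go wrong: O-alkylation and para C-alkylation may compete with ortho C-prenylation, and the product may be alkylated a second time. Fallback, setting out from 1 and coming back at 3: the prenyl group is delivered by a sigmatropic shift instead of a direct C-alkylation. Phenol 1 is O-alkylated with 3-chloro-3-methylbut-1-yne (K2CO3, KI, catalytic CuI, acetone) to 1-bromo-4-methoxy-2-[(2-methylbut-3-yn-2-yl)oxy]benzene F3. Semihydrogenation (H2, Pd/CaCO3 poisoned with Pb(OAc)2, quinoline) gives 1-bromo-4-methoxy-2-[(2-methylbut-3-en-2-yl)oxy]benzene F4. Its aromatic Claisen rearrangement (N,N-diethylaniline, 130 °C) can only reach the free ortho position and should give 3.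

Step 5. What may go wrong: the hydrogen-bonded, weakly nucleophilic phenoxide may open the epoxide slowly, leaving room for epoxide oligomerisation through the product alkoxide or for attack at the internal carbon. Fallback, setting out from 7 and 9 and coming back at 11: the ether bond is made by direct SN2 displacement on a protected halohydrin instead of epoxide opening. Chlorohydrin 7 is silylated (t-BuMe2SiCl, imidazole, DMF) to tert-butyl({(2R)-1-chloro-3-[4-methoxy-3-(3-methylbut-2-en-1-yl)-2-(prop-2-en-1-yloxy)phenyl]propan-2-yl}oxy)dimethylsilane F5, which can no longer close to the epoxide. Williamson alkylation of phenol 9 (Cs2CO3, catalytic NaI, DMF, 80 °C) gives 2-({(2R)-2-[(tert-butyldimethylsilyl)oxy]-3-[4-methoxy-3-(3-methylbut-2-en-1-yl)-2-(prop-2-en-1-yloxy)phenyl]propyl}oxy)-4-methoxy-6-(prop-2-en-1-yloxy)benzaldehyde F6. Bu4NF in THF removes the silyl group and gives 11.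

Further compounds
F1 | step 7 | 2,6-dihydroxy-3-{(2R)-3-hydroxy-2-[4-methoxy-3-(3-methylbut-2-en-1-yl)-2-(prop-2-en-1-yloxy)phenyl]propyl}-4-methoxybenzaldehyde | COc1ccc([C@H](CO)Cc2c(O)c(C=O)c(O)cc2OC)c(OCC=C)c1CC=C(C)C
F2 | step 7 | (3R)-7-hydroxy-5-methoxy-3-[4-methoxy-3-(3-methylbut-2-en-1-yl)-2-(prop-2-en-1-yloxy)phenyl]-3,4-dihydro-2H-chromene-8-carbaldehyde | COc1ccc([C@@H]2COc3c(C=O)c(O)cc(OC)c3C2)c(OCC=C)c1CC=C(C)C
F3 | step 1 | 1-bromo-4-methoxy-2-[(2-methylbut-3-yn-2-yl)oxy]benzene | COc1ccc(Br)c(OC(C)(C)C#C)c1
F4 | step 1 | 1-bromo-4-methoxy-2-[(2-methylbut-3-en-2-yl)oxy]benzene | COc1ccc(Br)c(OC(C)(C)C=C)c1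
F5 | step 5 | tert-butyl({(2R)-1-chloro-3-[4-methoxy-3-(3-methylbut-2-en-1-yl)-2-(prop-2-en-1-yloxy)phenyl]propan-2-yl}oxy)dimethylsilane | CC(C)(C)[Si](C)(C)O[C@@H](CCl)Cc1ccc(OC)c(CC=C(C)C)c1OCC=C
F6 | step 5 | 2-({(2R)-2-[(tert-butyldimethylsilyl)oxy]-3-[4-methoxy-3-(3-methylbut-2-en-1-yl)-2-(prop-2-en-1-yloxy)phenyl]propyl}oxy)-4-methoxy-6-(prop-2-en-1-yloxy)benzaldehyde | CC(C)(C)[Si](C)(C)O[C@@H](COc1cc(OC)cc(OCC=C)c1C=O)Cc1ccc(OC)c(CC=C(C)C)c1OCC=C
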